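**Retrosynthetic overview**

1. Target ⇐ phenol desilylation ⇐ oxidation of the C5′ carbinol ⇐ C12′–C13′ by Weinreb acylation of an (E)-vinyllithium (side chain numbered C1′ benzylic to C15′ carbinol).
2. Ar–C1′ and C4′–C5′ are made together, with the 2′E alkene, by a nickel-catalysed three-component union of a diarylzinc, isoprene and a (Z)-enal (proposed new method).
3. C7′–C8′: nickel-electrocatalytic decarboxylative alkenylation of a redox-active ester with (Z)-3-iodobut-2-en-1-ol, which carries in the 6′Z alkene (electrochemical key step).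
4. C9′–C10′: light-driven Giese addition of the radical from the Roche-ester iodide to acrylic acid; C11′ (R) is bought in methyl (R)-3-hydroxy-2-methylpropanoate.
5. No ring is built: the benzene ring is bought as 1-bromo-2-methoxy-3-methylbenzene and hydroxylated by C–H borylation/oxidation.

Assumption: the (R)-enantiomer of the Roche ester is a catalogue item, as both enantiomers are; the target is read as 2′E,6′Z,11′R,13′E.

**Route**

Step 1
Reactants: 1 methyl (R)-3-hydroxy-2-methylpropanoate
Product: 2 methyl (S)-3-iodo-2-methylpropanoate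
Conditions: [I][I] (iodine), PPh3, imidazole, CH2Cl2, 0 °C to rt
Reagents that add atoms: iodine, [I][I]
Why: Appel iodination replaces the primary hydroxyl by SN2 at CH2 and leaves the neighbouring stereocentre untouched, its descriptor changing from R to S only because CH2I outranks the ester.

Step 2
Reactants: 2 methyl (S)-3-iodo-2-methylpropanoate, 3 acrylic acid
Product: 4 (R)-6-methoxy-5-methyl-6-oxohexanoic acid
Conditions: (TMS)3SiH (1.3 equiv, syringe pump), 3 (4 equiv), MeCN, 390 nm LEDs, rt
Reagents that add atoms: none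
Why: Photochemical Giese reaction in which light-initiated silyl-radical iodine abstraction gives the primary C10′ radical that adds to the acrylic acid terminus and is reduced by Si–H, forming C9′–C10′ while the stereocentre (β to the radical) is retained.

Step 3
Reactants: 5 but-2-yn-1-ol
Product: 6 (Z)-3-iodobut-2-en-1-ol
Conditions: NaAlH2(OCH2CH2OMe)2 (Red-Al), THF, 0 °C to rt; then iodine, −78 to 0 °C
Reagents that add atoms: iodine, [I][I]
Why: Hydroxyl-directed trans-hydroalumination of the propargylic alkoxide gives a cyclic vinylalanate whose C–Al bond is iodinated with retention, which fixes iodine cis to CH2OH (Z).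

Step 4
Reactants: 4 (R)-6-methoxy-5-methyl-6-oxohexanoic acid, 6 (Z)-3-iodobut-2-en-1-ol
Product: 8 methyl (2R,6Z)-8-hydroxy-2,6-dimethyloct-6-enoate, via redox-active phthalimide ester 7 (not isolated)
Conditions: N-hydroxyphthalimide, DIC, DMF, rt (no DMAP); then 6, NiCl2·6H2O (20 mol%), 2,2′-bipyridine (40 mol%), AgNO3 (0.3 equiv), LiCl, DMF, Mg anode, reticulated vitreous carbon cathode, constant current, rt
Reagents that add atoms: N-hydroxyphthalimide, O=C1c2ccccc2C(=O)N1O (its atoms stay in 7 only)
Why: Nickel-electrocatalytic decarboxylative alkenylation in which cathodic reduction of the redox-active ester releases the C8′ radical, which is captured by the alkenylnickel species formed from the vinyl iodide with retention of the Z geometry, forming C7′–C8′ three carbons away from the untouched stereocentre.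

Step 5
Reactants: 8 methyl (2R,6Z)-8-hydroxy-2,6-dimethyloct-6-enoate
Product: 9 methyl (2R,6Z)-2,6-dimethyl-8-oxooct-6-enoate
Conditions: MnO2 (15 equiv), CH2Cl2, rt, short contact time
Reagents that add atoms: none
Why: Chemoselective allylic oxidation with manganese dioxide gives the neral-type (Z)-enal without affecting the ester or the stereocentre.

Step 6
Reactants: 10 1-bromo-2-methoxy-3-methylbenzene
Product: 12 3-bromo-4-methoxy-5-methylphenol, via aryl pinacol boronate 11 (not isolated)
Conditions: [Ir(OMe)(cod)]2 (1.5 mol%), 4,4′-di-tert-butyl-2,2′-bipyridine (3 mol%), B2pin2, THF, 80 °C; then Oxone (KHSO5), acetone/H2O, rt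
Reagents that add atoms: bis(pinacolato)diboron, CC1(C)OB(OC1(C)C)B1OC(C)(C)C(C)(C)O1 (boronate of 11); potassium peroxymonosulfate, [K+].[O-]S(=O)(=O)OO (oxygen of 12)
Why: Sterically controlled iridium-catalysed C–H borylation of the 1,2,3-trisubstituted arene occurs at the only position without an ortho substituent (para to OMe), and the C–B bond is oxidised to the phenol in the same pot.

Step 7
Reactants: 12 3-bromo-4-methoxy-5-methylphenol
Product: 13 (3-bromo-4-methoxy-5-methylphenoxy)(tert-butyl)dimethylsilane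
Conditions: TBSCl, imidazole, DMF, rt
Reagents that add atoms: tert-butyldimethylsilyl chloride, CC(C)(C)[Si](C)(C)Cl
Why: Standard silylation masks the electron-rich phenol against the organometallic and oxidation steps that follow.

Step 8
Reactants: 13 (3-bromo-4-methoxy-5-methylphenoxy)(tert-butyl)dimethylsilane, 14 isoprene, 9 methyl (2R,6Z)-2,6-dimethyl-8-oxooct-6-enoate
Product: 17 methyl (2R,6Z,10E)-12-{5-[(tert-butyldimethylsilyl)oxy]-2-methoxy-3-methylphenyl}-8-hydroxy-2,6,10-trimethyldodeca-6,10-dienoate (C8 epimers), via aryllithium 15 (not isolated), via diarylzinc 16 (not isolated)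
Conditions: 13 (2.4 equiv), t-BuLi (4.8 equiv), THF, −78 °C; ZnCl2 (1.2 equiv), −78 to 0 °C; then Ni(acac)2 (10 mol%), 14 (5 equiv), 9 (1.0 equiv), THF, 0 °C to rt; aq NH4Cl
Reagents that add atoms: tert-butyllithium, [Li]C(C)(C)C (lithium of 15); zinc dichloride, Cl[Zn]Cl (zinc of 16)
Why: Proposed new method: zerovalent nickel couples isoprene and the aldehyde oxidatively at the methyl-bearing diene terminus to give an η3-allyl oxanickelacycle, and aryl transfer from zinc followed by reductive elimination at the distal allyl terminus gives the 1,4-adduct with the (E)-trisubstituted alkene (the carbinol tether sits syn on the allyl), so Ar–C1′ and C4′–C5′ form in one step while C5′ arises as an epimer mixture that step 11 removes; the closest known reaction is the Kimura–Tamaru nickel-catalysed three-component connection of dimethylzinc, 1,3-dienes and aldehydes, not yet shown for a functionalised diarylzinc with isoprene and a (Z)-β,β-disubstituted enal.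

Step 9
Reactants: 18 2-methylbut-3-yn-2-ol
Product: 19 (E)-2-methyl-4-(tributylstannyl)but-3-en-2-ol
Conditions: Bu3SnH, AIBN (cat.), toluene, 85 °C
Reagents that add atoms: tributyltin hydride, CCCC[SnH](CCCC)CCCC
Why: Radical hydrostannation of the terminal alkyne gives the β-stannyl alkene, equilibrating under the stannyl-radical conditions to the (E)-isomer.

Step 10
Reactants: 17 methyl (2R,6Z,10E)-12-{5-[(tert-butyldimethylsilyl)oxy]-2-methoxy-3-methylphenyl}-8-hydroxy-2,6,10-trimethyldodeca-6,10-dienoate, 19 (E)-2-methyl-4-(tributylstannyl)but-3-en-2-ol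
Product: 22 (3E,6R,10Z,14E)-16-{5-[(tert-butyldimethylsilyl)oxy]-2-methoxy-3-methylphenyl}-2,12-dihydroxy-2,6,10,14-tetramethylhexadeca-3,10,14-trien-5-one (C12 epimers), via Weinreb amide 20 (not isolated), via dilithiated vinyl alkoxide 21 (not isolated)
Conditions: MeNHOMe·HCl (3 equiv), i-PrMgCl (7 equiv), THF, −20 to 0 °C; then 21 [from 19 (3.5 equiv), n-BuLi (7 equiv), THF, −78 to −30 °C], −78 to −20 °C; cold aq NH4Cl
Reagents that add atoms: N,O-dimethylhydroxylamine hydrochloride, CNOC.Cl (in 20 only); n-butyllithium, [Li]CCCC (lithium of 21)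
Why: Weinreb ketone synthesis in which the magnesium amide converts the ester into the N-methoxy-N-methylamide and the chelated tetrahedral adduct with the vinyllithium (E geometry kept through tin–lithium exchange) survives until the quench, which prevents over-addition and epimerisation at C11′.

Step 11
Reactants: 22 (3E,6R,10Z,14E)-16-{5-[(tert-butyldimethylsilyl)oxy]-2-methoxy-3-methylphenyl}-2,12-dihydroxy-2,6,10,14-tetramethylhexadeca-3,10,14-trien-5-one
Product: 23 (3E,6R,10Z,14E)-16-{5-[(tert-butyldimethylsilyl)oxy]-2-methoxy-3-methylphenyl}-2-hydroxy-2,6,10,14-tetramethylhexadeca-3,10,14-triene-5,12-dione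
Conditions: Dess–Martin periodinane (1.3 equiv), NaHCO3, CH2Cl2, 0 °C to rt
Reagents that add atoms: none
Why: Buffered Dess–Martin oxidation converts only the secondary allylic alcohol (the tertiary one is inert) into the ketone, merging the C5′ epimers without moving the 2′,3′-alkene into conjugation or epimerising C11′.

Step 12
Reactants: 23 (3E,6R,10Z,14E)-16-{5-[(tert-butyldimethylsilyl)oxy]-2-methoxy-3-methylphenyl}-2-hydroxy-2,6,10,14-tetramethylhexadeca-3,10,14-triene-5,12-dione
Product: 24 (3E,6R,10Z,14E)-2-hydroxy-16-(5-hydroxy-2-methoxy-3-methylphenyl)-2,6,10,14-tetramethylhexadeca-3,10,14-triene-5,12-dione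
Conditions: KHF2 (2 equiv), MeOH, rt
Reagents that add atoms: none
Why: Fluoride-mediated desilylation with KHF2 in methanol is selective for phenolic silyl ethers and mild enough to leave the β,γ-unsaturated ketone, both enones and the tertiary allylic alcohol intact.

**Compound list**

1 | methyl (R)-3-hydroxy-2-methylpropanoate ((R)-Roche ester) | OC[C@@H](C)C(=O)OC | starting material
2 | methyl (S)-3-iodo-2-methylpropanoate | IC[C@@H](C)C(=O)OC | intermediate
3 | acrylic acid | C=CC(=O)O | starting material
4 | (R)-6-methoxy-5-methyl-6-oxohexanoic acid | OC(=O)CCC[C@@H](C)C(=O)OC | intermediate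
5 | but-2-yn-1-ol | CC#CCO | starting material
6 | (Z)-3-iodobut-2-en-1-ol | OC/C=C(/C)I | intermediate
7 | 6-(1,3-dioxoisoindolin-2-yl) 1-methyl (R)-2-methylhexanedioate | O=C(CCC[C@@H](C)C(=O)OC)ON1C(=O)c2ccccc2C1=O | intermediate (not isolated)
8 | methyl (2R,6Z)-8-hydroxy-2,6-dimethyloct-6-enoate | OC/C=C(/C)CCC[C@@H](C)C(=O)OC | intermediate
9 | methyl (2R,6Z)-2,6-dimethyl-8-oxooct-6-enoate | O=C/C=C(/C)CCC[C@@H](C)C(=O)OC | intermediate
10 | 1-bromo-2-methoxy-3-methylbenzene | COc1c(C)cccc1Br | starting material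
11 | 2-(3-bromo-4-methoxy-5-methylphenyl)-4,4,5,5-tetramethyl-1,3,2-dioxaborolane | COc1c(C)cc(B2OC(C)(C)C(C)(C)O2)cc1Br | intermediate (not isolated)
12 | 3-bromo-4-methoxy-5-methylphenol | COc1c(C)cc(O)cc1Br | intermediate
13 | (3-bromo-4-methoxy-5-methylphenoxy)(tert-butyl)dimethylsilane | COc1c(C)cc(O[Si](C)(C)C(C)(C)C)cc1Br | intermediate
14 | isoprene (2-methylbuta-1,3-diene) | C=CC(C)=C | starting material
15 | {5-[(tert-butyldimethylsilyl)oxy]-2-methoxy-3-methylphenyl}lithium | COc1c(C)cc(O[Si](C)(C)C(C)(C)C)cc1[Li] | intermediate (not isolated)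
16 | bis{5-[(tert-butyldimethylsilyl)oxy]-2-methoxy-3-methylphenyl}zinc | COc1c(C)cc(O[Si](C)(C)C(C)(C)C)cc1[Zn]c1cc(O[Si](C)(C)C(C)(C)C)cc(C)c1OC | intermediate (not isolated)
17 | methyl (2R,6Z,10E)-12-{5-[(tert-butyldimethylsilyl)oxy]-2-methoxy-3-methylphenyl}-8-hydroxy-2,6,10-trimethyldodeca-6,10-dienoate (C8 epimers) | COc1c(C)cc(O[Si](C)(C)C(C)(C)C)cc1C/C=C(\C)CC(O)/C=C(/C)CCC[C@@H](C)C(=O)OC | intermediate
18 | 2-methylbut-3-yn-2-ol | CC(C)(O)C#C | starting material
19 | (E)-2-methyl-4-(tributylstannyl)but-3-en-2-ol | CCCC[Sn](CCCC)(CCCC)/C=C/C(C)(C)O | intermediate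
20 | (2R,6Z,10E)-12-{5-[(tert-butyldimethylsilyl)oxy]-2-methoxy-3-methylphenyl}-8-hydroxy-N-methoxy-N,2,6,10-tetramethyldodeca-6,10-dienamide (C8 epimers) | COc1c(C)cc(O[Si](C)(C)C(C)(C)C)cc1C/C=C(\C)CC(O)/C=C(/C)CCC[C@@H](C)C(=O)N(C)OC | intermediate (not isolated)
21 | lithium (E)-4-lithio-2-methylbut-3-en-2-olate | [Li]/C=C/C(C)(C)O[Li] | intermediate (not isolated)
22 | (3E,6R,10Z,14E)-16-{5-[(tert-butyldimethylsilyl)oxy]-2-methoxy-3-methylphenyl}-2,12-dihydroxy-2,6,10,14-tetramethylhexadeca-3,10,14-trien-5-one (C12 epimers) | COc1c(C)cc(O[Si](C)(C)C(C)(C)C)cc1C/C=C(\C)CC(O)/C=C(/C)CCC[C@@H](C)C(=O)/C=C/C(C)(C)O | intermediate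
23 | (3E,6R,10Z,14E)-16-{5-[(tert-butyldimethylsilyl)oxy]-2-methoxy-3-methylphenyl}-2-hydroxy-2,6,10,14-tetramethylhexadeca-3,10,14-triene-5,12-dione | COc1c(C)cc(O[Si](C)(C)C(C)(C)C)cc1C/C=C(\C)CC(=O)/C=C(/C)CCC[C@@H](C)C(=O)/C=C/C(C)(C)O | intermediate
24 | (3E,6R,10Z,14E)-2-hydroxy-16-(5-hydroxy-2-methoxy-3-methylphenyl)-2,6,10,14-tetramethylhexadeca-3,10,14-triene-5,12-dione (CNP0243623.1) | COc1c(C)cc(O)cc1C/C=C(\C)CC(=O)/C=C(/C)CCC[C@@H](C)C(=O)/C=C/C(C)(C)O | target

**Step count and risks**

Total steps: 12. Longest linear sequence: 8 (steps 1, 2, 4, 5, 8, 10, 11, 12).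

Most likely to fail, first: step 8, the proposed new three-component coupling. The risks are direct aryl addition to the aldehyde, 1,2- instead of 1,4-connection, and erosion of the 2′E geometry. The fallback uses known chemistry, sets out from 13 and 9 and comes back at 17. Bromide 13 is lithiated as before (15) and transmetallated with MgBr2·OEt2 to the arylmagnesium bromide F1. CuI-catalysed SN2′ opening of commercial 2-methyl-2-vinyloxirane then gives the (E)-allylic alcohol F2, and MsCl/LiCl/2,6-lutidine converts it into the allylic chloride F3. Reactive barium (from BaI2 and lithium biphenylide, THF, −78 °C) turns F3 into the allylbarium chloride F4, which adds to enal 9 through its α-carbon with retention of the alkene geometry (Yamamoto allylbarium addition) to give 17.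

Second: step 4, the electrochemical decarboxylative alkenylation. The risks are acylation of the free allylic hydroxyl of 6 by the redox-active ester, proto-decarboxylation, and sluggish coupling at the methyl-bearing vinyl carbon. The fallback sets out from 2 and 6 and comes back at 8, bypassing steps 2 and 4. Zinc insertion into 2 (Zn dust, DMF) gives the alkylzinc iodide F5, and Negishi coupling with vinyl bromide (Pd(PPh3)4) gives methyl (R)-2-methylpent-4-enoate F6. Hydroboration with 9-BBN gives the B-alkyl borane F7, and B-alkyl Suzuki–Miyaura coupling with 6 (Pd(dppf)Cl2, AsPh3, Cs2CO3, DMF/H2O) gives 8 with retention of the Z geometry.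

Third: step 10, the one-pot ester-to-enone conversion. The risks are incomplete amide formation next to the free alcohol, slow tin–lithium exchange of the stannyl alkoxide, and loss of material in the one-pot sequence. The fallback sets out from 17 and comes back at 22. Weinreb amide 20 is isolated and treated with vinylmagnesium bromide to give the vinyl ketone F8. Cross-metathesis of F8 with commercial 2-methylbut-3-en-2-ol (Hoveyda–Grubbs second-generation catalyst, RuCl2(H2IMes)(=CH-C6H4-2-O-i-Pr), CH2Cl2, 40 °C) then gives 22 as the E-enone.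

**Further compounds**

F1 | step 8 | {5-[(tert-butyldimethylsilyl)oxy]-2-methoxy-3-methylphenyl}magnesium bromide | COc1c(C)cc(O[Si](C)(C)C(C)(C)C)cc1[Mg]Br
F2 | step 8 | (E)-4-{5-[(tert-butyldimethylsilyl)oxy]-2-methoxy-3-methylphenyl}-2-methylbut-2-en-1-ol | COc1c(C)cc(O[Si](C)(C)C(C)(C)C)cc1C/C=C(\C)CO
F3 | step 8 | tert-butyl{3-[(E)-4-chloro-3-methylbut-2-en-1-yl]-4-methoxy-5-methylphenoxy}dimethylsilane | COc1c(C)cc(O[Si](C)(C)C(C)(C)C)cc1C/C=C(\C)CCl
F4 | step 8 | {(E)-4-{5-[(tert-butyldimethylsilyl)oxy]-2-methoxy-3-methylphenyl}-2-methylbut-2-en-1-yl}barium chloride | COc1c(C)cc(O[Si](C)(C)C(C)(C)C)cc1C/C=C(\C)C[Ba]Cl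
F5 | step 4 | [(S)-3-methoxy-2-methyl-3-oxopropyl]zinc iodide | I[Zn]C[C@@H](C)C(=O)OC
F6 | step 4 | methyl (R)-2-methylpent-4-enoate | C=CC[C@@H](C)C(=O)OC
F7 | step 4 | methyl (R)-5-(9-borabicyclo[3.3.1]nonan-9-yl)-2-methylpentanoate | B1(CCC[C@@H](C)C(=O)OC)C2CCCC1CCC2
F8 | step 10 | (4R,8Z,12E)-14-{5-[(tert-butyldimethylsilyl)oxy]-2-methoxy-3-methylphenyl}-10-hydroxy-4,8,12-trimethyltetradeca-1,8,12-trien-3-one | COc1c(C)cc(O[Si](C)(C)C(C)(C)C)cc1C/C=C(\C)CC(O)/C=C(/C)CCC[C@@H](C)C(=O)C=C
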